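The O6–C7(=O) bridge of the 6-oxabicyclo[3.2.1]octane-7,8-dione is read as one molecule of CO2 laid across the α (C1) and α′ (C5) carbons of the C8 ketone in the carbocycle C1–C2–C3–C4–C5–C8. The last step therefore stitches CO2 onto a monocyclic 2-isobutyryl-3,3-dimethyl-4,6-diprenylcyclohexanone. Its bis-enolate is carboxylated at the ring terminus (C7–C1). Iodine(III) umpolung of the remaining diketone enolate then lets the new carboxylate close on C5 (O6–C5). One flask thus creates the lactone ring and both quaternary bridgeheads. Both are relayed from the single C3 stereocentre, which is set at the outset by an enamine-catalysed Michael addition.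

Key step: step 8

Remark: prenyl = 3-methylbut-2-en-1-yl; 1 is taken as a catalogue aldehyde; the sense of induction in step 1 follows the usual steric-shielding model of diarylprolinol ethers; the enolisable centres C2/C6 and the carbinol carbon in 10–14 are carried as epimer mixtures because each is erased in step 7 or step 8.

Step 1
Reactants: 1 5-methylhex-4-enal; 2 methyl vinyl ketone
Product: 3 (2S)-5-methyl-2-(3-oxobutyl)hex-4-enal
Conditions: (S)-2-[methoxy(diphenyl)methyl]pyrrolidine (5 mol %), ethyl 3,4-dihydroxybenzoate (20 mol %), neat, 4 °C
Reagents that add atoms: none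
Why: Enamine-catalysed asymmetric Michael addition, in which the diphenyl(methoxy)methyl group shields one face of the E-enamine of 1, so that 2 adds to the open face and sets the (S) centre that becomes C3 of the target.

Step 2
Reactants: 3 (2S)-5-methyl-2-(3-oxobutyl)hex-4-enal
Product: 5 (4S)-4-prenylcyclohex-2-en-1-one, via ketol 4 (not isolated)
Conditions: LiOH, i-PrOH, rt
Reagents that add atoms: none
Why: Intramolecular aldol condensation (6-enolexo closure of the methyl ketone enolate on the aldehyde, then E1cB loss of water), which should outrun epimerisation of the aldehyde α-centre and turn it into the less acidic γ-position of the enone.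

Step 3
Reactants: 5 (4S)-4-prenylcyclohex-2-en-1-one
Product: 6 trimethyl{[(3S,4S)-3-methyl-4-prenylcyclohex-1-en-1-yl]oxy}silane (methyl trans to prenyl)
Conditions: MeMgBr, CuI·2LiCl (10 mol %), TMSCl, THF, −78 → −40 °C; Et3N quench
Reagents that add atoms: methylmagnesium bromide, C[Mg]Br; chlorotrimethylsilane, C[Si](C)(C)Cl
Why: Copper-catalysed, TMSCl-accelerated conjugate addition that delivers methyl anti to the C4 prenyl group (a transient centre) and fixes the enolate regiochemistry as the silyl enol ether.

Step 4
Reactants: 6 trimethyl{[(3S,4S)-3-methyl-4-prenylcyclohex-1-en-1-yl]oxy}silane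
Product: 7 (4S)-3-methyl-4-prenylcyclohex-2-en-1-one
Conditions: Pd(OAc)2 (10 mol %), O2 (1 atm), DMSO, rt
Reagents that add atoms: none
Why: Saegusa–Ito oxidation, in which the oxo-π-allylpalladium species has only the C3–H available for β-hydride elimination, so the enone is restored regiospecifically and the isolated trisubstituted alkene should stay untouched.

Step 5
Reactants: 7 (4S)-3-methyl-4-prenylcyclohex-2-en-1-one; 8 prenyl bromide
Product: 10 (4R)-3-methyl-4,6-diprenylcyclohex-2-en-1-one (C6 epimers), via lithium dienolate 9 (not isolated)
Conditions: LDA (1.05 equiv), THF, −78 °C; then 8, −78 → −20 °C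
Reagents that add atoms: none
Why: Kinetic α′-deprotonation of the enone gives the cross-conjugated dienolate, which is alkylated at C6 by the allylic bromide (enolate SN2 alkylation) without touching C4, whose descriptor changes only through CIP priorities.

Step 6
Reactants: 10 (4R)-3-methyl-4,6-diprenylcyclohex-2-en-1-one; 11 isobutyraldehyde
Product: 13 (4R)-2-(1-hydroxy-2-methylpropyl)-3,3-dimethyl-4,6-diprenylcyclohexan-1-one (diastereomer mixture), via bromomagnesium enolate 12 (not isolated)
Conditions: MeMgBr, CuBr·SMe2 (20 mol %), THF, −40 → 0 °C; then 11, −78 °C; aq NH4Cl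
Reagents that add atoms: methylmagnesium bromide, C[Mg]Br
Why: Tandem copper-catalysed conjugate addition/aldol reaction, in which the second methyl group completes the gem-dimethyl carbon and the regiodefined enolate is trapped at C2 before it can equilibrate towards the tertiary C6–H.

Step 7
Reactants: 13 (4R)-2-(1-hydroxy-2-methylpropyl)-3,3-dimethyl-4,6-diprenylcyclohexan-1-one
Product: 14 (4R)-3,3-dimethyl-2-(2-methylpropanoyl)-4,6-diprenylcyclohexan-1-one (C2/C6 epimers and enol forms)
Conditions: Dess–Martin periodinane, CH2Cl2, 0 °C → rt
Reagents that add atoms: none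
Why: Dess–Martin oxidation converts the β-hydroxy ketone into the 1,3-diketone under near-neutral conditions that avoid retro-aldol cleavage and leave the prenyl alkenes intact.

Step 8
Reactants: 14 (4R)-3,3-dimethyl-2-(2-methylpropanoyl)-4,6-diprenylcyclohexan-1-one; 15 carbon dioxide
Product: 19 (1R,3R,5R)-4,4-dimethyl-5-(2-methylpropanoyl)-1,3-diprenyl-6-oxabicyclo[3.2.1]octane-7,8-dione (target), via dilithium bis-enolate 16 (not isolated), via dilithium carboxylate enolate 17 (not isolated), via iodine(III) enolate 18 (not isolated)
Conditions: LiTMP (2.4 equiv), THF, −78 → −20 °C; CO2 (1 atm), −78 °C, then Ar purge; PhI(OAc)2 (1.1 equiv), −78 → 0 °C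
Reagents that add atoms: none
Why: Proposed new method: LiTMP removes the C2–H and the ring C6–H of 14 (C5 and C1 of 19) to give bis-enolate 16, whose more basic ring terminus attacks CO2 (forming C7–C1) to give 17; the surviving exocyclic enolate then binds PhI(OAc)2 through oxygen (18), which reverses the polarity of C5, and the carboxylate oxygen displaces PhI and acetate in an SN2′ sense (forming O6–C5). The closest known reaction types are the γ-carboxylation of 1,3-diketone dianions, the iodine(III) oxylactonisation of keto and diketo acids and the Effenberger α,α′-annulation of cyclohexanone enol ethers; new is their merger into an oxidative (3+2) annulation of CO2 that closes a bridge at a fully substituted, neopentyl carbon. The only ring closed is the five-membered keto-lactone O6–C7–C1–C8–C5, by 5-exo-trig attack of the axial carboxylate on the exocyclic C5=C(O–I) bond, which completes the bicyclo[3.2.1] frame. C1 is set by axial attack of CO2 on the sofa conformer of 16 that keeps the C3 prenyl group equatorial, on the face that carries only the axial C3–H, whereas the other face demands a twist-boat that meets the axial C4 methyl group; C5 is then fixed by the tether, since the carboxylate can reach only its own face. The step needs ring-methine over isopropyl-methine deprotonation (the isopropylidene enolate would suffer severe allylic strain against the congested C5/C4 region), γ-C- over α-C- or O-carboxylation (the diketonate is the weaker, more hindered nucleophile and its carboxylation is reversible) and enolate over prenyl oxidation (an anionic enolate engages PhI(OAc)2 at −78 °C, where unactivated trisubstituted alkenes are inert, and no halonium source is present that could trigger halolactonisation). Lactonisation should outrun acetate transfer because it is intramolecular.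

Compound list
1 | 5-methylhex-4-enal | CC(C)=CCCC=O | starting material
2 | methyl vinyl ketone | C=CC(C)=O | starting material
3 | (2S)-5-methyl-2-(3-oxobutyl)hex-4-enal | CC(C)=CC[C@@H](C=O)CCC(C)=O | intermediate
4 | (4S)-3-hydroxy-4-prenylcyclohexan-1-one (ketol, not isolated) | CC(C)=CC[C@@H]1CCC(=O)CC1O | intermediate
5 | (4S)-4-prenylcyclohex-2-en-1-one | CC(C)=CC[C@@H]1CCC(=O)C=C1 | intermediate
6 | trimethyl{[(3S,4S)-3-methyl-4-prenylcyclohex-1-en-1-yl]oxy}silane | CC(C)=CC[C@@H]1CCC(O[Si](C)(C)C)=C[C@H]1C | intermediate
7 | (4S)-3-methyl-4-prenylcyclohex-2-en-1-one | CC(C)=CC[C@@H]1CCC(=O)C=C1C | intermediate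
8 | prenyl bromide (1-bromo-3-methylbut-2-ene) | CC(C)=CCBr | starting material
9 | lithium cross-conjugated dienolate of 7 (not isolated) | [Li+].CC(C)=CC[C@@H]1CC=C([O-])C=C1C | intermediate
10 | (4R)-3-methyl-4,6-diprenylcyclohex-2-en-1-one (C6 epimers) | CC(C)=CC[C@@H]1CC(CC=C(C)C)C(=O)C=C1C | intermediate
11 | isobutyraldehyde | CC(C)C=O | starting material
12 | bromomagnesium (4R)-3,3-dimethyl-4,6-diprenylcyclohex-1-en-1-olate (not isolated) | CC(C)=CC[C@@H]1CC(CC=C(C)C)C(O[Mg]Br)=CC1(C)C | intermediate
13 | (4R)-2-(1-hydroxy-2-methylpropyl)-3,3-dimethyl-4,6-diprenylcyclohexan-1-one (diastereomer mixture) | CC(C)=CC[C@@H]1CC(CC=C(C)C)C(=O)C(C(O)C(C)C)C1(C)C | intermediate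
14 | (4R)-3,3-dimethyl-2-(2-methylpropanoyl)-4,6-diprenylcyclohexan-1-one | CC(C)=CC[C@@H]1CC(CC=C(C)C)C(=O)C(C(=O)C(C)C)C1(C)C | intermediate
15 | carbon dioxide | O=C=O | starting material
16 | dilithium bis-enolate of 14 (not isolated) | [Li+].[Li+].CC(C)=CC[C@@H]1CC(CC=C(C)C)=C([O-])C(=C([O-])C(C)C)C1(C)C | intermediate
17 | dilithium carboxylate enolate, carboxylate axial and trans to the ring prenyl group (not isolated) | [Li+].[Li+].CC(C)=CC[C@@H]1C[C@@](CC=C(C)C)(C([O-])=O)C(=O)C(=C([O-])C(C)C)C1(C)C | intermediate
18 | O-bound acetoxy(phenyl)-λ3-iodanyl enolate of the lithium carboxylate (not isolated) | [Li+].CC(C)=CC[C@@H]1C[C@@](CC=C(C)C)(C([O-])=O)C(=O)C(=C(OI(OC(C)=O)c2ccccc2)C(C)C)C1(C)C | intermediate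
19 | (1R,3R,5R)-4,4-dimethyl-5-(2-methylpropanoyl)-1,3-diprenyl-6-oxabicyclo[3.2.1]octane-7,8-dione | CC(C)=CC[C@@H]1C[C@@]2(CC=C(C)C)C(=O)O[C@](C(=O)C(C)C)(C2=O)C1(C)C | target

Total step count: 8. Longest linear sequence: 8.

Steps most likely to fail

Step 8 (Proposed new method). Several processes could defeat it:
- deprotonation at the isopropyl methine instead of the ring methine;
- loss of CO2 from the β-keto carboxylate before oxidation;
- one-electron oxidation of the enolate followed by radical cyclisation onto a prenyl group;
- acetate transfer in place of the tethered carboxylate;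
- plain failure of closure at the congested carbon.

The fallback sets out from 14 and comes back at 19. It separates the two bond formations and uses the natural polarity of C5. Bis-enolate 16 would be C-acylated with diphenyl carbonate (Claisen-type γ-acylation of a diketone dianion) to give the phenyl β-keto ester F1. KHMDS followed by 2-(phenylsulfonyl)-3-phenyloxaziridine (Davis oxidation) would then hydroxylate the diketone carbon to the tertiary alcohol F2. Its alkoxide, when formed syn to the ester, would close by 5-exo-trig acyl substitution with loss of phenoxide to give 19.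

Step 6. The 1,4-addition may be slow at a β,β-disubstituted enone flanked by the C4 substituent. Proton transfer may scramble the enolate, and the crowded aldolate may undergo retro-aldol cleavage. The fallback sets out from 10 and comes back at 13. The copper-catalysed methyl addition would be run in the presence of TMSCl and the product isolated as the silyl enol ether F3. This would then be joined to 11 in a Mukaiyama aldol reaction (BF3·OEt2, CH2Cl2, −78 °C), so that the aldehyde rather than the hindered nucleophile is activated.

Step 5. Proton exchange between product and dienolate may lead to double alkylation, and γ-deprotonation may erode the C4 centre. The fallback sets out from 7 and comes back at 14. Enone 7 would be taken directly through the methyl addition/aldol sequence to the monoprenyl hydroxy ketone F4, and through Dess–Martin oxidation to the monoprenyl diketone F5. The dianion of F5 (LDA, 2.2 equiv) would be alkylated by 8 at the ring CH2 (γ-alkylation of a 1,3-diketone dianion).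

Further compounds
F1 | step 8 | phenyl (1R,5R)-4,4-dimethyl-3-(2-methylpropanoyl)-2-oxo-1,5-diprenylcyclohexane-1-carboxylate | CC(C)=CC[C@@H]1C[C@@](CC=C(C)C)(C(=O)Oc2ccccc2)C(=O)C(C(=O)C(C)C)C1(C)C
F2 | step 8 | phenyl (1R,3R,5R)-3-hydroxy-4,4-dimethyl-3-(2-methylpropanoyl)-2-oxo-1,5-diprenylcyclohexane-1-carboxylate | CC(C)=CC[C@@H]1C[C@@](CC=C(C)C)(C(=O)Oc2ccccc2)C(=O)[C@](O)(C(=O)C(C)C)C1(C)C
F3 | step 6 | {[(4R)-3,3-dimethyl-4,6-diprenylcyclohex-1-en-1-yl]oxy}trimethylsilane | CC(C)=CC[C@@H]1CC(CC=C(C)C)C(O[Si](C)(C)C)=CC1(C)C
F4 | step 5 | (4S)-2-(1-hydroxy-2-methylpropyl)-3,3-dimethyl-4-prenylcyclohexan-1-one | CC(C)=CC[C@@H]1CCC(=O)C(C(O)C(C)C)C1(C)C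
F5 | step 5 | (4S)-3,3-dimethyl-2-(2-methylpropanoyl)-4-prenylcyclohexan-1-one | CC(C)=CC[C@@H]1CCC(=O)C(C(=O)C(C)C)C1(C)C
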